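**Retrosynthetic overview**
- The target flavonol is reached by one acid treatment that frees O3, O3' and O5' (methoxymethyl ethers) and O7 (tert-butyl ether); ring A is the last ring formed.
- Ring A is grafted onto the preformed pyranone ring C by thermal ring expansion of a 4-methoxy-4-(pyranon-6-yl)cyclobutenone: 4π ring opening, then 6π closure that forms C4a–C5.
- Feature used: in ring A, C5–OH and C8–OMe are para, the C7 oxygen sits next to C8 and C6 carries hydrogen. This is the pattern a 3-alkoxy-4-methoxycyclobutenone with an alkenyl group on C4 delivers, with pyranone C5/C6 becoming C4a/C8a.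
- The cyclobutenone comes from C6-lithiation of a 2-aryl-3-(methoxymethoxy)pyranone, addition to 3-tert-butoxycyclobutenedione (from di-tert-butyl squarate) and O-methylation.
- The ring B–ring C bond (C1'–C2) comes from Suzuki coupling of 2-iodo-3-(methoxymethoxy)pyranone (from pyromeconic acid) with a ring B boronate made from 2-methoxyresorcinol by C–H borylation; rings B, C and the four-membered ring are bought.

Key step: step 10

Remark on the chemistry: the four hydroxyls to be freed are carried as three methoxymethyl ethers and one tert-butyl ether, so that one acid step releases them and the ring B boronate can be made by sterically controlled C–H borylation (benzyl ethers would offer competing aryl C–H bonds). The pyranone is numbered throughout with the aryl group at C2, the oxygen substituent at C3 and hydrogens at C5 and C6. The target has no stereocentre; intermediates with one stereocentre are racemic.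

Step 1
Reactants: 1 3,4-di-tert-butoxycyclobut-3-ene-1,2-dione (di-tert-butyl squarate)
Product: 2 2,3-di-tert-butoxy-4-hydroxycyclobut-2-en-1-one (racemic)
Conditions: LiAlH(OtBu)3, THF, −78 → 0 °C; H2O work-up
Reagents that add atoms: none
Why: The bulky aluminium hydride should deliver one hydride to one of the two equivalent carbonyl groups (1,2-reduction) and stop at the hydroxycyclobutenone, whose new stereocentre is racemic and disappears in step 2.

Step 2
Reactants: 2 2,3-di-tert-butoxy-4-hydroxycyclobut-2-en-1-one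
Product: 3 3-tert-butoxycyclobut-3-ene-1,2-dione
Conditions: (CF3CO)2O, CH2Cl2, −78 → 0 °C; cold aq NaHCO3 wash
Reagents that add atoms: none
Why: Trifluoroacetylation of the hydroxyl and ionisation should give a tert-butoxy-stabilised cyclobutenyl cation that loses the tert-butyl group from its oxocarbenium oxygen (acid-promoted hydroxycyclobutenone-to-cyclobutenedione rearrangement), which leaves one vinylogous tert-butyl ester.

Step 3
Reactants: 4 3-hydroxy-4H-pyran-4-one (pyromeconic acid)
Product: 5 3-hydroxy-2-iodo-4H-pyran-4-one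
Conditions: NIS, DMF, 0 °C → rt, dark
Reagents that add atoms: N-iodosuccinimide, O=C1CCC(=O)N1I
Why: Electrophilic iodination of the enol should go to C2, ortho to the hydroxyl and next to the ring oxygen, the position at which 3-hydroxy-4-pyranones take electrophiles in their aldol, Mannich and bromination chemistry.

Step 4
Reactants: 5 3-hydroxy-2-iodo-4H-pyran-4-one
Product: 6 2-iodo-3-(methoxymethoxy)-4H-pyran-4-one
Conditions: MOMCl, iPr2NEt, CH2Cl2, 0 °C → rt
Reagents that add atoms: chloromethyl methyl ether, COCCl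
Why: O-Alkylation of the acidic enolic hydroxyl with chloromethyl methyl ether and Hünig's base (Williamson-type acetal formation) should be clean, as no other nucleophilic site is present.

Step 5
Reactants: 7 2-methoxybenzene-1,3-diol (2-methoxyresorcinol)
Product: 8 2-methoxy-1,3-bis(methoxymethoxy)benzene
Conditions: MOMCl, iPr2NEt, CH2Cl2, 0 °C → rt
Reagents that add atoms: chloromethyl methyl ether, COCCl
Why: Both phenolic hydroxyls should be converted to methoxymethyl ethers by the same Williamson-type alkylation.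

Step 6
Reactants: 8 2-methoxy-1,3-bis(methoxymethoxy)benzene
Product: 9 2-[4-methoxy-3,5-bis(methoxymethoxy)phenyl]-4,4,5,5-tetramethyl-1,3,2-dioxaborolane
Conditions: B2pin2, [Ir(OMe)(cod)]2 (cat), 4,4'-di-tert-butyl-2,2'-bipyridine (cat), THF, 80 °C
Reagents that add atoms: bis(pinacolato)diboron, CC1(C)OB(OC1(C)C)B1OC(C)(C)C(C)(C)O1
Why: Sterically controlled iridium-catalysed C–H borylation (Hartwig–Miyaura type) should go to C5, the only ring C–H without an ortho substituent, and the substrate has no other aryl C–H bonds.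

Step 7
Reactants: 6 2-iodo-3-(methoxymethoxy)-4H-pyran-4-one; 9 2-[4-methoxy-3,5-bis(methoxymethoxy)phenyl]-4,4,5,5-tetramethyl-1,3,2-dioxaborolane
Product: 10 2-[4-methoxy-3,5-bis(methoxymethoxy)phenyl]-3-(methoxymethoxy)-4H-pyran-4-one
Conditions: Pd(dppf)Cl2 (cat), K2CO3, 1,4-dioxane/H2O, 70 °C
Reagents that add atoms: none
Why: Suzuki–Miyaura coupling should be fast because the carbon–iodine bond at C2 is that of a vinylogous acyl iodide and the boronate has no ortho substituents.

Step 8
Reactants: 10 2-[4-methoxy-3,5-bis(methoxymethoxy)phenyl]-3-(methoxymethoxy)-4H-pyran-4-one; 3 3-tert-butoxycyclobut-3-ene-1,2-dione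
Product: 13 6-(2-tert-butoxy-1-hydroxy-4-oxocyclobut-2-en-1-yl)-2-[4-methoxy-3,5-bis(methoxymethoxy)phenyl]-3-(methoxymethoxy)-4H-pyran-4-one (racemic), via C6-lithiopyranone 11 (not isolated), via lithium alkoxide adduct 12 (not isolated)
Conditions: lithium 2,2,6,6-tetramethylpiperidide (LiTMP), THF, −78 °C; then 3, THF, −78 °C; sat aq NH4Cl, −78 °C → rt
Reagents that add atoms: none
Why: The hindered amide should remove the C6 hydrogen, the only one next to the ring oxygen (as in the C2-lithiation of chromones), and the organolithium should then add 1,2 to the ketone-like carbonyl of 3 (the one bonded to the tert-butoxy-bearing carbon, not the vinylogous ester carbonyl), as organolithiums do with alkoxycyclobutenediones, giving a racemic quaternary carbinol.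

Step 9
Reactants: 13 6-(2-tert-butoxy-1-hydroxy-4-oxocyclobut-2-en-1-yl)-2-[4-methoxy-3,5-bis(methoxymethoxy)phenyl]-3-(methoxymethoxy)-4H-pyran-4-one
Product: 14 6-(2-tert-butoxy-1-methoxy-4-oxocyclobut-2-en-1-yl)-2-[4-methoxy-3,5-bis(methoxymethoxy)phenyl]-3-(methoxymethoxy)-4H-pyran-4-one (racemic)
Conditions: MeI, Ag2O, 4 Å MS, MeCN, rt, dark
Reagents that add atoms: iodomethane, CI
Why: Silver oxide-assisted O-methylation (Purdie type) of the fairly acidic tertiary hydroxyl of a 4-hydroxycyclobutenone runs under near-neutral conditions that should spare the pyranone carbonyl, the acetals and the vinylogous tert-butyl ester, and the racemic stereocentre is not touched.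

Step 10
Reactants: 14 6-(2-tert-butoxy-1-methoxy-4-oxocyclobut-2-en-1-yl)-2-[4-methoxy-3,5-bis(methoxymethoxy)phenyl]-3-(methoxymethoxy)-4H-pyran-4-one
Product: 17 7-tert-butoxy-5-hydroxy-8-methoxy-2-[4-methoxy-3,5-bis(methoxymethoxy)phenyl]-3-(methoxymethoxy)-4H-chromen-4-one, via Z-dienylketene 15 (not isolated), via 4aH-dienone 16 (not isolated)
Conditions: toluene (0.01 M, degassed, argon), 110 °C
Reagents that add atoms: none
Why: Heating opens the four-membered ring by conrotatory 4π-electrocyclic cleavage of the C(=O)–C(OMe) bond to the dienylketene 15, whose ketene carbon (future C5) then bonds to pyranone C5 (future C4a) in a disrotatory 6π-electrocyclisation, and the dienone 16 enolises to the chelated C5 phenol. The closest known reaction type is the Moore ring expansion of 4-aryl-, 4-heteroaryl- and 4-alkenyl-4-alkoxycyclobutenones to annulated hydroquinone monoethers. Ring A is closed as a six-membered carbocycle by 6π-electrocyclisation across the ketene C=C bond, the C(OtBu)=C(OMe) bond and the C5=C6 bond of the pyranone, which is only weakly aromatic and gives up its C5 hydrogen on tautomerisation. No stereocentre is set, since the racemic quaternary carbon of 14 becomes the sp2 carbon C8 and the transient C4a centre of 16 is erased by enolisation. The step needs the methoxy group to turn outward in the ring opening so that the pyranone lies cis to the ketene, which the outward preference of oxygen donors secures and the acceptor character of the pyranon-6-yl group reinforces, while any ketene of the other geometry can only revert. It also needs closure at pyranone C5, the only position within reach and the nucleophilic α-carbon of the vinylogous ester, and the 5-OH, 7-O, 8-OMe pattern follows from the site of addition in step 8.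

Step 11
Reactants: 17 7-tert-butoxy-5-hydroxy-8-methoxy-2-[4-methoxy-3,5-bis(methoxymethoxy)phenyl]-3-(methoxymethoxy)-4H-chromen-4-one
Product: 18 2-(3,5-dihydroxy-4-methoxyphenyl)-3,5,7-trihydroxy-8-methoxy-4H-chromen-4-one (CNP0103387.0)
Conditions: HCl (3 M in MeOH), 45 °C
Reagents that add atoms: none
Why: Acid-catalysed acetal exchange with methanol should free the three methoxymethyl-protected hydroxyls and acidolysis should cleave the aryl tert-butyl ether, while the two aryl methyl ethers are inert to methanolic HCl and methanol traps the released cations.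

**Compound list**
1 | 3,4-di-tert-butoxycyclobut-3-ene-1,2-dione (di-tert-butyl squarate) | CC(C)(C)OC1=C(OC(C)(C)C)C(=O)C1=O | starting material
2 | 2,3-di-tert-butoxy-4-hydroxycyclobut-2-en-1-one (racemic) | CC(C)(C)OC1=C(OC(C)(C)C)C(O)C1=O | intermediate
3 | 3-tert-butoxycyclobut-3-ene-1,2-dione | CC(C)(C)OC1=CC(=O)C1=O | intermediate
4 | 3-hydroxy-4H-pyran-4-one (pyromeconic acid) | O=c1ccocc1O | starting material
5 | 3-hydroxy-2-iodo-4H-pyran-4-one | O=c1ccoc(I)c1O | intermediate
6 | 2-iodo-3-(methoxymethoxy)-4H-pyran-4-one | COCOc1c(I)occc1=O | intermediate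
7 | 2-methoxybenzene-1,3-diol (2-methoxyresorcinol) | COc1c(O)cccc1O | starting material
8 | 2-methoxy-1,3-bis(methoxymethoxy)benzene | COCOc1cccc(OCOC)c1OC | intermediate
9 | 2-[4-methoxy-3,5-bis(methoxymethoxy)phenyl]-4,4,5,5-tetramethyl-1,3,2-dioxaborolane | COCOc1cc(B2OC(C)(C)C(C)(C)O2)cc(OCOC)c1OC | intermediate
10 | 2-[4-methoxy-3,5-bis(methoxymethoxy)phenyl]-3-(methoxymethoxy)-4H-pyran-4-one | COCOc1cc(-c2occc(=O)c2OCOC)cc(OCOC)c1OC | intermediate
11 | 6-lithio-2-[4-methoxy-3,5-bis(methoxymethoxy)phenyl]-3-(methoxymethoxy)-4H-pyran-4-one | [Li]c1cc(=O)c(OCOC)c(-c2cc(OCOC)c(OC)c(OCOC)c2)o1 | intermediate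
12 | lithium 2-tert-butoxy-1-{6-[4-methoxy-3,5-bis(methoxymethoxy)phenyl]-5-(methoxymethoxy)-4-oxo-4H-pyran-2-yl}-4-oxocyclobut-2-en-1-olate (racemic) | [Li]OC1(C(OC(C)(C)C)=CC1=O)c1cc(=O)c(OCOC)c(-c2cc(OCOC)c(OC)c(OCOC)c2)o1 | intermediate
13 | 6-(2-tert-butoxy-1-hydroxy-4-oxocyclobut-2-en-1-yl)-2-[4-methoxy-3,5-bis(methoxymethoxy)phenyl]-3-(methoxymethoxy)-4H-pyran-4-one (racemic) | O=C1C=C(OC(C)(C)C)C1(O)c1cc(=O)c(OCOC)c(-c2cc(OCOC)c(OC)c(OCOC)c2)o1 | intermediate
14 | 6-(2-tert-butoxy-1-methoxy-4-oxocyclobut-2-en-1-yl)-2-[4-methoxy-3,5-bis(methoxymethoxy)phenyl]-3-(methoxymethoxy)-4H-pyran-4-one (racemic) | O=C1C=C(OC(C)(C)C)C1(OC)c1cc(=O)c(OCOC)c(-c2cc(OCOC)c(OC)c(OCOC)c2)o1 | intermediate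
15 | (3Z)-3-tert-butoxy-4-methoxy-4-{6-[4-methoxy-3,5-bis(methoxymethoxy)phenyl]-5-(methoxymethoxy)-4-oxo-4H-pyran-2-yl}buta-1,3-dien-1-one | O=C=C/C(OC(C)(C)C)=C(/OC)c1cc(=O)c(OCOC)c(-c2cc(OCOC)c(OC)c(OCOC)c2)o1 | intermediate
16 | 7-tert-butoxy-8-methoxy-2-[4-methoxy-3,5-bis(methoxymethoxy)phenyl]-3-(methoxymethoxy)-4aH-chromene-4,5-dione (racemic) | O=C1C=C(OC(C)(C)C)C(OC)=C2OC(-c3cc(OCOC)c(OC)c(OCOC)c3)=C(OCOC)C(=O)C12 | intermediate
17 | 7-tert-butoxy-5-hydroxy-8-methoxy-2-[4-methoxy-3,5-bis(methoxymethoxy)phenyl]-3-(methoxymethoxy)-4H-chromen-4-one | COCOc1cc(-c2oc3c(OC)c(OC(C)(C)C)cc(O)c3c(=O)c2OCOC)cc(OCOC)c1OC | intermediate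
18 | 2-(3,5-dihydroxy-4-methoxyphenyl)-3,5,7-trihydroxy-8-methoxy-4H-chromen-4-one | COc1c(O)cc(-c2oc3c(OC)c(O)cc(O)c3c(=O)c2O)cc1O | target

Total step count: 11. Longest linear sequence: 7 steps (steps 3, 4, 7, 8, 9, 10, 11 from pyromeconic acid; equally steps 5, 6, 7, 8, 9, 10, 11 from 2-methoxyresorcinol).

**Steps most likely to fail**

Step 8. Deprotonation may not stay at C6, because the ring B hydrogens lie between a methoxymethoxy group and the pyranone. The lithiopyranone may also be lost by ring opening or by addition to unmetalated 10 before it meets 3. The fallback sets out from 10 and returns at 13. Kinetic lithiation is replaced by thermodynamically controlled magnesiation with TMPMgCl·LiCl (THF, −30 → −20 °C), which should give the thermally stable 6-(chloromagnesio)-2-[4-methoxy-3,5-bis(methoxymethoxy)phenyl]-3-(methoxymethoxy)-4H-pyran-4-one F1. This Grignard-type reagent is added to 3 at −40 °C to give the chloromagnesium alkoxide of the carbinol F2, and NH4Cl work-up gives 13.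

Step 10. If closure of the ketene onto pyranone C5 needs long heating, thermal or trace-acid-induced loss of isobutene from the vinylogous tert-butyl ester of 14 may outrun ring opening. The fallback sets out from 10 and returns at 18; it replaces the tert-butyl group by the thermally robust isopropyl group. Commercial diisopropyl squarate (CC(C)OC1=C(OC(C)C)C(=O)C1=O) is reduced with LiAlH(OtBu)3 to 4-hydroxy-2,3-di(propan-2-yloxy)cyclobut-2-en-1-one F3. Catalytic conc HCl in CH2Cl2 then removes propan-2-ol to give 3-(propan-2-yloxy)cyclobut-3-ene-1,2-dione F4. The lithiopyranone 11, made from 10 as in step 8, adds to F4 to give 6-(1-hydroxy-4-oxo-2-(propan-2-yloxy)cyclobut-2-en-1-yl)-2-[4-methoxy-3,5-bis(methoxymethoxy)phenyl]-3-(methoxymethoxy)-4H-pyran-4-one F5. Ag2O and MeI give its methyl ether F6, and thermolysis in toluene or in p-xylene at 138 °C should give 5-hydroxy-8-methoxy-2-[4-methoxy-3,5-bis(methoxymethoxy)phenyl]-3-(methoxymethoxy)-7-(propan-2-yloxy)-4H-chromen-4-one F7. BCl3 (CH2Cl2, −78 → 0 °C, then MeOH) should cleave the isopropyl ether and the three methoxymethyl ethers and keep the two methyl ethers, neither of which is ortho or peri to the carbonyl group, to give 18.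

Step 9. The crowded tertiary hydroxyl may alkylate slowly, so that ring opening or retro-addition of the carbinol on the basic silver oxide, or methylation at the pyranone carbonyl oxygen, takes over. The fallback sets out from 13 and returns at 17; the methyl group is introduced after ring A is made. Heating 13 itself (toluene, 110 °C, argon) should run the same 4π/6π sequence on the free carbinol and give the hydroquinone 7-tert-butoxy-5,8-dihydroxy-2-[4-methoxy-3,5-bis(methoxymethoxy)phenyl]-3-(methoxymethoxy)-4H-chromen-4-one F8; any quinone formed by air is reduced back with Na2S2O4. MeI (1.1 equiv), K2CO3, acetone, rt, under argon should then methylate O8 only, since the O5 hydrogen is held in the hydrogen bond to the C4 carbonyl, giving 17.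

**Further compounds**
F1 | step 8 | 6-(chloromagnesio)-2-[4-methoxy-3,5-bis(methoxymethoxy)phenyl]-3-(methoxymethoxy)-4H-pyran-4-one | Cl[Mg]c1cc(=O)c(OCOC)c(-c2cc(OCOC)c(OC)c(OCOC)c2)o1
F2 | step 8 | chloromagnesium 2-tert-butoxy-1-{6-[4-methoxy-3,5-bis(methoxymethoxy)phenyl]-5-(methoxymethoxy)-4-oxo-4H-pyran-2-yl}-4-oxocyclobut-2-en-1-olate (racemic) | Cl[Mg]OC1(C(OC(C)(C)C)=CC1=O)c1cc(=O)c(OCOC)c(-c2cc(OCOC)c(OC)c(OCOC)c2)o1
F3 | step 10 | 4-hydroxy-2,3-di(propan-2-yloxy)cyclobut-2-en-1-one (racemic) | CC(C)OC1=C(OC(C)C)C(O)C1=O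
F4 | step 10 | 3-(propan-2-yloxy)cyclobut-3-ene-1,2-dione | CC(C)OC1=CC(=O)C1=O
F5 | step 10 | 6-(1-hydroxy-4-oxo-2-(propan-2-yloxy)cyclobut-2-en-1-yl)-2-[4-methoxy-3,5-bis(methoxymethoxy)phenyl]-3-(methoxymethoxy)-4H-pyran-4-one (racemic) | O=C1C=C(OC(C)C)C1(O)c1cc(=O)c(OCOC)c(-c2cc(OCOC)c(OC)c(OCOC)c2)o1
F6 | step 10 | 6-(1-methoxy-4-oxo-2-(propan-2-yloxy)cyclobut-2-en-1-yl)-2-[4-methoxy-3,5-bis(methoxymethoxy)phenyl]-3-(methoxymethoxy)-4H-pyran-4-one (racemic) | O=C1C=C(OC(C)C)C1(OC)c1cc(=O)c(OCOC)c(-c2cc(OCOC)c(OC)c(OCOC)c2)o1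
F7 | step 10 | 5-hydroxy-8-methoxy-2-[4-methoxy-3,5-bis(methoxymethoxy)phenyl]-3-(methoxymethoxy)-7-(propan-2-yloxy)-4H-chromen-4-one | COCOc1cc(-c2oc3c(OC)c(OC(C)C)cc(O)c3c(=O)c2OCOC)cc(OCOC)c1OC
F8 | step 9 | 7-tert-butoxy-5,8-dihydroxy-2-[4-methoxy-3,5-bis(methoxymethoxy)phenyl]-3-(methoxymethoxy)-4H-chromen-4-one | COCOc1cc(-c2oc3c(O)c(OC(C)(C)C)cc(O)c3c(=O)c2OCOC)cc(OCOC)c1OC
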